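**Retrosynthetic overview** (disconnections listed from the first bond made to the last)
1. Ring B aryl–CH2 bond: octa-1,7-diene 1 is hydroborated at one end with 9-BBN 2 and coupled (B-alkyl Suzuki–Miyaura, via borane 4) with 1-(benzyloxy)-4-bromobenzene 3 to give alkene 5.
2. Key disconnection, ring A C(=O)–CH2 bond: a new cobalt-catalysed anti-Markovnikov hydroacylation of alkene 5 with 2-hydroxy-6-methoxybenzaldehyde 6 gives ketone 7.
3. Last disconnection, O–benzyl: hydrogenolysis of 7 gives target 8.
4. Rings: no ring is built. Both benzene rings are bought intact; ring B (from 3) is attached first and ring A (from 6) second.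

Assumption: the target has no stereocentre and no stereogenic double bond, so it is made as the one achiral compound drawn and no SMILES needs stereo descriptors.

**Step 1**
Reactants: 1 octa-1,7-diene; 2 9-borabicyclo[3.3.1]nonane (9-BBN); 3 1-(benzyloxy)-4-bromobenzene
Product: 5 1-(benzyloxy)-4-(oct-7-en-1-yl)benzene, via B-(oct-7-en-1-yl)-9-BBN 4 (not isolated)
Conditions: 1 (5 equiv), 2 (1 equiv, 0.5 M in THF), 0 °C to rt, 3 h; excess 1 removed in vacuo; then 3 (0.85 equiv), PdCl2(dppf) (3 mol %; dppf = 1,1'-bis(diphenylphosphino)ferrocene), 3 M aq NaOH (3 equiv), THF, 65 °C, 12 h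
Reagents that add atoms: none
Why: Brown hydroboration with 9-BBN is anti-Markovnikov and, with 1 in fivefold excess, stops at one alkene, and the primary B-alkyl-9-BBN then transfers its alkyl group in a Suzuki–Miyaura B-alkyl cross-coupling that leaves the benzyl ether and the remaining terminal alkene untouched; no stereocentre is formed.

**Step 2**
Reactants: 5 1-(benzyloxy)-4-(oct-7-en-1-yl)benzene; 6 2-hydroxy-6-methoxybenzaldehyde
Product: 7 9-[4-(benzyloxy)phenyl]-1-(2-hydroxy-6-methoxyphenyl)nonan-1-one
Conditions: 6 (1.3 equiv), CoBr2 (5 mol %), dcype (1,2-bis(dicyclohexylphosphino)ethane, 6 mol %), Zn dust (10 mol %), K3PO4 (10 mol %), MeCN, 70 °C, 16 h, N2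
Reagents that add atoms: none
Why: Proposed new method: cobalt-catalysed, phenoxide-chelation-assisted intermolecular hydroacylation, in which Zn reduces CoBr2/dcype to monovalent cobalt, which binds 6 as its phenoxide and inserts into the formyl C–H to give a five-membered acyl(hydrido) chelate of trivalent cobalt that is held against decarbonylation; the 1-alkene of 5 then inserts into Co–H with cobalt at the terminal carbon (steric control by the bulky bisphosphine), C(acyl)–C(sp3) reductive elimination forms the linear ketone, and proton transfer from fresh 6 releases 7; the closest known reaction type is the rhodium-catalysed linear hydroacylation of 1-alkenes with salicylaldehydes, together with low-valent cobalt hydroacylation of 1,3-dienes and tethered alkenes, whereas a cobalt catalyst has, to my knowledge, not been shown for a salicylaldehyde with an unactivated 1-alkene; no stereocentre is formed.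

**Step 3**
Reactants: 7 9-[4-(benzyloxy)phenyl]-1-(2-hydroxy-6-methoxyphenyl)nonan-1-one
Product: 8 1-(2-hydroxy-6-methoxyphenyl)-9-(4-hydroxyphenyl)nonan-1-one
Conditions: H2 (1 atm), 10% Pd/C (5 mol % Pd), EtOAc, rt, 2 h
Reagents that add atoms: none
Why: Catalytic hydrogenolysis of a benzyl aryl ether over Pd/C is much faster than reduction of the hindered, intramolecularly hydrogen-bonded, di-ortho-substituted aryl ketone, and the aryl methyl ether is inert; no stereocentre is present.

**Compound list**
1 | octa-1,7-diene | C=CCCCCC=C | starting material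
2 | 9-borabicyclo[3.3.1]nonane (9-BBN) | B1C2CCCC1CCC2 | starting material
3 | 1-(benzyloxy)-4-bromobenzene | Brc1ccc(OCc2ccccc2)cc1 | starting material
4 | 9-(oct-7-en-1-yl)-9-borabicyclo[3.3.1]nonane | C=CCCCCCCB1C2CCCC1CCC2 | intermediate
5 | 1-(benzyloxy)-4-(oct-7-en-1-yl)benzene | C=CCCCCCCc1ccc(OCc2ccccc2)cc1 | intermediate
6 | 2-hydroxy-6-methoxybenzaldehyde | COc1cccc(O)c1C=O | starting material
7 | 9-[4-(benzyloxy)phenyl]-1-(2-hydroxy-6-methoxyphenyl)nonan-1-one | COc1cccc(O)c1C(=O)CCCCCCCCc1ccc(OCc2ccccc2)cc1 | intermediate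
8 | 1-(2-hydroxy-6-methoxyphenyl)-9-(4-hydroxyphenyl)nonan-1-one | COc1cccc(O)c1C(=O)CCCCCCCCc1ccc(O)cc1 | target

**Total step count:** 3. **Longest linear sequence:** 3 steps (1 → 5 → 7 → 8).

**Steps most likely to fail**

Step 2 (the proposed new cobalt hydroacylation). The risks are no turnover, decarbonylation of 6, or cobalt hydride walking the alkene inward. The fallback uses known chemistry and replaces the C–H addition by a ketone enolate alkylation; it sets out from 5 and comes back at 7. Ozonolysis of 5 (O3, CH2Cl2, −78 °C; then Me2S) gives 7-[4-(benzyloxy)phenyl]heptanal F1. NaBH4 in MeOH at 0 °C reduces it to 7-[4-(benzyloxy)phenyl]heptan-1-ol F2. PPh3, I2 and imidazole in CH2Cl2 convert this into 1-(benzyloxy)-4-(7-iodoheptyl)benzene F3. Commercial 1-(2-hydroxy-6-methoxyphenyl)ethan-1-one (COc1cccc(O)c1C(C)=O) is treated with LiN(iPr)2 (2.2 equiv) in THF at −78 °C to give the dilithium phenoxide-enolate of 1-(2-hydroxy-6-methoxyphenyl)ethan-1-one F4. F4 is alkylated at its methyl carbon by F3 (THF/DMPU, −78 °C to rt) and, after aqueous work-up, gives 7.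

Step 1 (mono-hydroboration and B-alkyl coupling). The risks are double hydroboration of the diene and slow coupling of the electron-rich aryl bromide. The fallback inverts the polarity of the coupling and needs no diene desymmetrisation; it sets out from 3 and comes back at 5. Mg turnings in THF convert 3 into [4-(benzyloxy)phenyl]magnesium bromide F5. F5 is coupled with commercial 8-bromooct-1-ene (C=CCCCCCCBr) under Li2CuCl4 (3 mol %) in THF/NMP at 0 °C to give 5.

Step 3 (hydrogenolysis). The risk is partial reduction of the aryl ketone. The fallback replaces the benzyl group by a fluoride-labile silyl group so that no hydrogenation is needed; it sets out from borane 4 and comes back at 8. Borane 4 is coupled with commercial (4-bromophenoxy)tri(propan-2-yl)silane (CC(C)[Si](Oc1ccc(Br)cc1)(C(C)C)C(C)C) using PdCl2(dppf) and K3PO4 in THF/DMF/H2O at 60 °C, to give tri(propan-2-yl)[4-(oct-7-en-1-yl)phenoxy]silane F6. Hydroacylation of F6 with 6 under the conditions of step 2 gives 1-(2-hydroxy-6-methoxyphenyl)-9-(4-{[tri(propan-2-yl)silyl]oxy}phenyl)nonan-1-one F7. Bu4NF in THF at 0 °C then gives 8.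

**Further compounds**
F1 | step 2 | 7-[4-(benzyloxy)phenyl]heptanal | O=CCCCCCCc1ccc(OCc2ccccc2)cc1
F2 | step 2 | 7-[4-(benzyloxy)phenyl]heptan-1-ol | OCCCCCCCc1ccc(OCc2ccccc2)cc1
F3 | step 2 | 1-(benzyloxy)-4-(7-iodoheptyl)benzene | ICCCCCCCc1ccc(OCc2ccccc2)cc1
F4 | step 2 | dilithium phenoxide-enolate of 1-(2-hydroxy-6-methoxyphenyl)ethan-1-one | [Li+].[Li+].COc1cccc([O-])c1C(=C)[O-]
F5 | step 1 | [4-(benzyloxy)phenyl]magnesium bromide | Br[Mg]c1ccc(OCc2ccccc2)cc1
F6 | step 3 | tri(propan-2-yl)[4-(oct-7-en-1-yl)phenoxy]silane | C=CCCCCCCc1ccc(O[Si](C(C)C)(C(C)C)C(C)C)cc1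
F7 | step 3 | 1-(2-hydroxy-6-methoxyphenyl)-9-(4-{[tri(propan-2-yl)silyl]oxy}phenyl)nonan-1-one | COc1cccc(O)c1C(=O)CCCCCCCCc1ccc(O[Si](C(C)C)(C(C)C)C(C)C)cc1
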